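All runs come from a simulation for substances that don't exist; noise was put on by code.

**The runs.** North-east and south-west are the flasks I can read. They carry the same second substrate and free enzyme as the flasks asked about, and they differ in the charge of starting material.

the same everywhere: second substrate 0.0594 M; free enzyme 0.35 µM

| run | starting material | remark | time |
|---|---|---|---|
| north-east | 0.0066 M | run made earlier |  |
| south-west | 0.061 M | run made earlier |  |
| larch | 0.0060 M |  | 6.0 h |
| elm | 0.015 M |  | 6.0 h |
| ash | 0.025 M |  | 6.0 h |
| birch | 0.050 M |  | 6.0 h |

| run | time / h | target / % | starting material / % |
|---|---|---|---|
| north-east | 0.667 | 2 | 94 |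
| north-east | 1.33 | 8 | 92 |
| north-east | 2.00 | 12 | 88 |
| north-east | 2.50 | 17 | 83 |
| north-east | 3.00 | 22 | 80 |
| north-east | 4.00 | 25 | 69 |
| south-west | 0.667 | 3 | 97 |
| south-west | 1.33 | 7 | 96 |
| south-west | 2.00 | 9 | 93 |
| south-west | 2.50 | 10 | 91 |
| south-west | 3.00 | 10 | 90 |
| south-west | 4.00 | 12 | 89 |

(scatter of a reading: 2 percentage points)

- what was read earlier has a scatter of 2 percentage points, one standard deviation
- "hardly changes" means that all values lie within two and a half points (for a concentration: within two and a half percent of the largest)

- amount of target at the end, in percent of the starting material charged for larch, elm, ash, birch, in this order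
- how the row runs (rises all the way / hardly changes / falls all the way / falls, then rises / rises, then falls)

**The charge.** By hand, the fraction made stays level with charge if the rate grows in step with the charge, and falls if the rate lags. It lags: after 4.00 h, north-east has made 25% of its charge and south-west 12%. Time divided by fraction made gives 16.0 h for north-east and 33.3 h for south-west. These are the hours a flask needs for its whole charge at the pace kept so far, and I call this the clearing time. With enzyme and second substrate held fixed, a saturating enzyme gives a clearing time that is straight in the charge: this is the Hanes plot, charge over rate against charge. So I draw that line through the two runs.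

**The time.** By hand, a steady clearing time makes the fraction grow in step with time. North-east reads 16.7 h at 2.00 h, then 16.0 h, so it holds. South-west reads 22.2 h at 2.00 h, then 33.3 h, so it lengthens, but each reading carries 2 percentage points. I carry the latest readings forward to 6.0 h.

**The others.** Second substrate and free enzyme are charged at 0.0594 M and 0.35 µM in every flask, so along the row I turn the charge of starting material and leave these two charges as they are. Starting material is the limiting reagent, with the largest charge below second substrate.

**My row.** The line gives 15.8 h for larch, 18.7 h for elm, 21.9 h for ash and 29.8 h for birch. Dividing 6.0 h by each gives 38.0%, 32.1%, 27.4% and 20.1%, so my row falls all the way.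

**The forecast.** It stands lower than mine, at 32%, 27%, 22% and 16%, and says the row falls all the way, on the ground that “percent yield should fall as charge rises”.

**The flask.** It gives 36.5%, 32.0%, 28.0% and 21.0%, and the row falls all the way.

    second substrate + loaded enzyme ⇌ second complex (K = 7.00 M⁻¹, k = 1500 M⁻¹ s⁻¹)
    first complex ⇌ loaded enzyme + first product (K = 0.0710 M, k = 4.00 s⁻¹)
    second complex → free enzyme + target (k = 34.0 s⁻¹)
    starting material + free enzyme ⇌ first complex (K = 17.0 M⁻¹, k = 8100 M⁻¹ s⁻¹)

**The catalyst.** These values make the clearing time 16.4 h in larch and 28.6 h in birch, 1.74 times as long, while free enzyme at 6.00 h goes from 91.5% of the catalyst charged, the resting state of larch, to 50.2% in birch. In larch at that time, the forward step onto free enzyme gives starting material a half-life of 0.074 h, against 19 h for second substrate onto loaded enzyme, and in larch second complex falls back 6.3 times faster than it goes on at 2.69 h.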